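| setting | south-east | west | cedar | oak |
|---|---|---|---|---|
| electrophile | 1.5 M | 1.5 M | 1.5 M | 1.5 M |
| nucleophile | 1.5 M | 1.5 M | 1.50 M | 1.50 M |
| free base | 0.29 M | 0.72 M | 0.900 M | 0.450 M |
| remark | run made earlier | run made earlier |  |  |
| time |  |  | 10 min | 10 min |

| run | time / min | electrophile / % | product / % |
|---|---|---|---|
| south-east | 0.667 | 86.4 | 13.8 |
| south-east | 2.00 | 70.0 | 29.2 |
| south-east | 4.00 | 60.3 | 40.9 |
| south-east | 5.00 | 58.1 | 42.1 |
| south-east | 8.00 | 53.0 | 47.8 |
| south-east | 10.0 | 51.9 | 49.9 |
| west | 0.667 | 85.2 | 13.7 |
| west | 2.00 | 71.0 | 29.0 |
| west | 4.00 | 59.0 | 39.3 |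
| west | 5.00 | 57.4 | 43.7 |
| west | 8.00 | 52.0 | 47.6 |
| west | 10.0 | 50.7 | 50.0 |

(readings scatter by 0.5 percentage points)

* part of the electrophile that has reacted at the end, cedar
* part of the electrophile that has reacted at the end, oak
* what raising the concentration of free base from its lowest to its highest value here does to the part of the electrophile that has reacted (changes below 5 percentage points count as none) (it rises / it falls / no change)

- what may be going on: electrophile + nucleophile <-> acid set free + product; nucleophile + acid set free <-> protonated nucleophile; acid set free + free base <-> salt of the base

- If you want to know how far this flask gets in 10 min, keep the books on the nucleophile and reckon the fraction left, not the fraction made. Call X the part of the electrophile that has reacted, and E and N the charges of electrophile and nucleophile.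
- Enter the first loss: each electrophile that reacts takes one nucleophile into product and sets one acid free.
- Enter the second loss by asking where that acid lands. Compare the earlier runs: free base stands at 0.29 M in south-east and 0.72 M in west, yet product at 10.0 min reads 49.9% and 50.0%, a difference of 0.1 percentage points with a scatter of 0.5 points. So book the acid against the nucleophile, a second one lost per electrophile.
- Close the books: the fraction of nucleophile left is f = 1 − 2X·E/N. Setting f to zero gives the stall conversion, X_s = N/(2E), the conversion at which these books have entered the whole charge of nucleophile, here the limiting reagent. For these charges, 50.0%.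
- Read it on the west run: f reads 12.6% at 5.00 min and 0% at 10.0 min, each reading carrying the scatter of product, doubled.
- Commit: cedar and oak share E and N with the earlier runs, so my reckoning gives 50.0% for both, with no trend.
- Set beside it the forecast: 49.8% for cedar, 49.5% for oak, and no change, holding of the free base that “it is effectively a spectator here”.

    electrophile + nucleophile ⇌ acid set free + product (K = 0.500, k = 0.00300 M⁻¹ s⁻¹)
    nucleophile + acid set free ⇌ protonated nucleophile, settled at all times (K = 3300 M⁻¹)
    acid set free + free base ⇌ salt of the base (K = 21000 M⁻¹, k = 0.160 M⁻¹ s⁻¹)

- The flask gives 49.4% for cedar and 48.9% for oak against X_s of 50.0%, and the trend is no change, a change of 0.57 points. In cedar, the half-life of electrophile by the forward step alone lengthens from 5.1 min at 1.48 min to 41 min at 10.0 min, long against the run time of 10 min. At that time cedar holds 6.3% of its nucleophile free, with 0.664 M of protonated nucleophile, more than the 0.0760 M of salt of the base. Past X_s, cedar reaches 75.3% at 100 min. Now take a neighbour of cedar charged with 0.90 M of nucleophile: X_s is 30.0%, and that flask gives 31.3%.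

The readings were generated by integration for an exercise; the scatter is artificial.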